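## Retrosynthetic overview

1. C3–Br is installed last, by electrophilic bromination of 5,6-dibromo-1-methylindole.
2. The pyrrole ring is the only ring made (the benzene ring is bought). It is closed at N1–C7a by intramolecular Cu-catalysed N-arylation of 2-(methylamino)-1-(2,4,5-tribromophenyl)ethanol, and the indolin-3-ol then loses water to aromatise.
3. The key bond is C2–C3: the carbonyl carbon of 2,4,5-tribromobenzaldehyde is joined to an aminomethyl carbanion equivalent, MeNH–CH2(−). This is delivered as the non-stabilised azomethine ylide from sarcosine and formaldehyde, so an aldehyde carbon and an iminium-type carbon (both acceptors in normal polarity) are joined, and N1, N-CH3 and C2 arrive in one piece.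
4. The aldehyde comes from 1,2,4,5-tetrabromobenzene by mono Br/Mg exchange and formylation; the symmetry of the tetrabromide fixes the 5,6-dibromo pattern without any regiochemical question.

Assumption: the target has no stereocentre, so no enantiocontrol is needed; the oxazolidine, amino alcohol and indolinol intermediates are racemic and their one stereocentre is erased on aromatisation.

## Route

Step 1
Reactants: 1 1,2,4,5-tetrabromobenzene
Product: 3 2,4,5-tribromobenzaldehyde, via aryl Grignard 2 (not isolated)
Conditions: i-PrMgCl·LiCl (1.05 equiv), THF, −20 °C, 2 h; DMF (2 equiv), −20 °C → rt; aq. HCl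
Reagents that add atoms: N,N-dimethylformamide, CN(C)C=O
Why: Knochel Br/Mg exchange with the turbo-Grignard followed by Bouveault formylation; the four C–Br bonds of 1 are equivalent so only one mono-Grignard can form, a second exchange is much slower on the electron-rich arylmagnesium, and the ortho-bromoaryl Grignard is stable below 0 °C.

Step 2
Reactants: 3 2,4,5-tribromobenzaldehyde; 4 sarcosine (N-methylglycine); 5 paraformaldehyde
Product: 8 2-(methylamino)-1-(2,4,5-tribromophenyl)ethan-1-ol (racemic), via azomethine ylide 6 (not isolated), via oxazolidine 7 (not isolated)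
Conditions: sarcosine (2 equiv), (CH2O)n (4 equiv), PhMe, reflux, Dean–Stark, 6 h; then 3 M HCl, EtOH, 60 °C; NaOH work-up
Reagents that add atoms: none
Why: Decarboxylative condensation of sarcosine with formaldehyde gives the non-stabilised azomethine ylide 6, whose N-bound carbon acts as an aminomethyl carbanion and attacks the electron-poor aldehyde carbon of 3 in a regioselective 1,3-dipolar cycloaddition to C=O (5-aryloxazolidine 7), and acid hydrolysis of the N,O-acetal frees the 1,2-amino alcohol; the carbinol stereocentre forms racemic and is removed in step 3.

Step 3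
Reactants: 8 2-(methylamino)-1-(2,4,5-tribromophenyl)ethan-1-ol
Product: 10 5,6-dibromo-1-methyl-1H-indole, via indolin-3-ol 9 (not isolated)
Conditions: CuI (10 mol %), L-proline (20 mol %), K2CO3 (2 equiv), DMSO, 70 °C, Ar; extractive work-up, then TsOH·H2O (5 mol %), PhMe, 50 °C
Reagents that add atoms: none
Why: Ullmann-type intramolecular Cu-catalysed N-arylation in which the amino alcohol chelates copper and only the C–Br ortho to the side chain can close a five-membered ring, so the other two aryl bromides remain; the 3-hydroxyindoline then loses water under acid (E1 through the nitrogen-stabilised benzylic cation) to aromatise, erasing the stereocentre.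

Step 4
Reactants: 10 5,6-dibromo-1-methyl-1H-indole
Product: 11 3,5,6-tribromo-1-methyl-1H-indole
Conditions: NBS (1.0 equiv), DMF, 0 °C, 1 h, dark
Reagents that add atoms: N-bromosuccinimide, O=C1CCC(=O)N1Br
Why: Electrophilic aromatic substitution at C3, by far the most nucleophilic position of an N-alkylindole, so one equivalent of NBS at 0 °C brominates there while C2 and the deactivated dibromobenzo ring do not react.

## Compound list

1 | 1,2,4,5-tetrabromobenzene | Brc1cc(Br)c(Br)cc1Br | starting material
2 | (2,4,5-tribromophenyl)magnesium chloride (LiCl complex) | Cl[Mg]c1cc(Br)c(Br)cc1Br | intermediate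
3 | 2,4,5-tribromobenzaldehyde | O=Cc1cc(Br)c(Br)cc1Br | intermediate
4 | sarcosine (N-methylglycine) | CNCC(=O)O | starting material
5 | paraformaldehyde (formaldehyde source, (CH2O)n) | C=O | starting material
6 | N-methyl azomethine ylide (CH2=N+(CH3)–CH2−) | C=[N+](C)[CH2-] | intermediate
7 | 3-methyl-5-(2,4,5-tribromophenyl)-1,3-oxazolidine (racemic) | CN1COC(C1)c2cc(Br)c(Br)cc2Br | intermediate
8 | 2-(methylamino)-1-(2,4,5-tribromophenyl)ethan-1-ol (racemic) | CNCC(O)c1cc(Br)c(Br)cc1Br | intermediate
9 | 5,6-dibromo-1-methylindolin-3-ol (racemic) | CN1CC(O)c2cc(Br)c(Br)cc21 | intermediate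
10 | 5,6-dibromo-1-methyl-1H-indole | Cn1ccc2cc(Br)c(Br)cc21 | intermediate
11 | 3,5,6-tribromo-1-methyl-1H-indole | Cn1cc(Br)c2cc(Br)c(Br)cc21 | target

## Step count and risks

Total step count: 4. Longest linear sequence: 4 (from 1; 4 and 5 are bought).

Most likely to fail, in this order:

Step 2. The ylide can be used up by formaldehyde itself, sarcosine can condense with the aryl aldehyde instead, and the ortho-bromine hinders the carbonyl. The fallback sets out from 3: Corey–Chaykovsky methylenation (Me3S+ I−, powdered KOH, MeCN, 60 °C) gives 2-(2,4,5-tribromophenyl)oxirane F1, and excess methylamine (40 % aq., EtOH, 50 °C, sealed tube) opens it at the unhindered CH2 to come back to the route at 8.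

Step 3. Copper may also attack the two other C–Br bonds (oligomers, hydrodebromination), or the free alkoxide may interfere. The fallback sets out from 8: Jones oxidation of the N-protonated amino alcohol (CrO3/H2SO4, acetone, 0 °C) and isolation as the salt gives 2-(methylamino)-1-(2,4,5-tribromophenyl)ethan-1-one hydrochloride F2. K2CO3 in degassed DMF (80 °C) then frees the amine, which displaces the bromide ortho to the now activating ketone (intramolecular SNAr, no metal) to give 5,6-dibromo-1-methylindolin-3-one F3. NaBH4 (MeOH, 0 °C) reduces the ketone, and the fallback comes back to the route at 9, which the acid treatment of step 3 takes on to 10.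

Step 1. The tetrabromide is poorly soluble at low temperature, and double exchange or aryne formation from the ortho-bromoaryl Grignard is possible on warming. The fallback sets out from 1 (3 equiv, the excess is recovered): Suzuki–Miyaura mono-vinylation with potassium vinyltrifluoroborate (PdCl2(dppf), K2CO3, THF/H2O, 70 °C) gives 2,4,5-tribromostyrene F4, and Lemieux–Johnson cleavage (cat. OsO4, NaIO4, 2,6-lutidine, dioxane/H2O, rt) comes back to the route at 3.

## Further compounds

F1 | step 2 | 2-(2,4,5-tribromophenyl)oxirane (racemic) | C1OC1c1cc(Br)c(Br)cc1Br
F2 | step 3 | 2-(methylamino)-1-(2,4,5-tribromophenyl)ethan-1-one hydrochloride | CNCC(=O)c1cc(Br)c(Br)cc1Br.Cl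
F3 | step 3 | 5,6-dibromo-1-methylindolin-3-one | CN1CC(=O)c2cc(Br)c(Br)cc21
F4 | step 1 | 2,4,5-tribromostyrene | C=Cc1cc(Br)c(Br)cc1Br
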